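The C40 tetrol is cut at C11=C12 and C11'=C12' into a C10 dialdehyde and two C15 ylides, both made from one (3S,5R,6S)-5,6-epoxy C15 ester. The disconnection on which everything rests is that the 2,5-dihydrofuran ring (O, C5', C6', C7', C8') is never built as such: its allylic ether C8'–O with the C6'=C7' alkene is the 1,3-transposed isomer of a C5'–C6' oxirane carrying the C7'=C8' alkene. The last step is the biomimetic acid-triggered vinyl-oxirane to dihydrofuran ring expansion (three- to five-membered), which moves O from C6' to C8', shifts the alkene into the ring and sets C8'. Its precursor is the all-E 5',6'-epoxy tetrol.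

Key step: step 16

Remark: carotenoid numbering is used (primed atoms belong to the dihydrofuran half); (4R,6R)-actinol, triethyl 3-methyl-4-phosphonocrotonate and 2,7-dimethylocta-2,4,6-trienedial are taken as commercial.

Step 1
Reactants: 1 (4R,6R)-4-hydroxy-2,2,6-trimethylcyclohexan-1-one; 2 tert-butyldimethylsilyl chloride
Product: 3 (4R,6R)-4-(tert-butyldimethylsilyloxy)-2,2,6-trimethylcyclohexan-1-one
Conditions: TBSCl, imidazole, DMF, rt
Reagents that add atoms: tert-butyldimethylsilyl chloride, CC(C)(C)[Si](C)(C)Cl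
Why: Imidazole-promoted silyl ether formation on the secondary alcohol; the TBS group later keeps O3 from taking part in the oxirane openings, and no stereocentre is touched.

Step 2
Reactants: 3 (4R,6R)-4-(tert-butyldimethylsilyloxy)-2,2,6-trimethylcyclohexan-1-one; 4 N-phenylbis(trifluoromethanesulfonimide)
Product: 6 (4R)-4-(tert-butyldimethylsilyloxy)-2,6,6-trimethylcyclohex-1-en-1-yl trifluoromethanesulfonate, via lithium enolate 5 (not isolated)
Conditions: LDA, THF, −78 °C; then PhNTf2, −78 to 0 °C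
Reagents that add atoms: N-phenylbis(trifluoromethanesulfonimide), O=S(=O)(N(c1ccccc1)S(=O)(=O)C(F)(F)F)C(F)(F)F
Why: Only C6 carries an α-hydrogen, so a single tetrasubstituted enolate forms and is O-triflated (enol triflate formation); the C6 stereocentre is erased on purpose and C4 is untouched.

Step 3
Reactants: 6 (4R)-4-(tert-butyldimethylsilyloxy)-2,6,6-trimethylcyclohex-1-en-1-yl trifluoromethanesulfonate; 7 carbon monoxide; 8 methanol
Product: 9 methyl (4R)-4-(tert-butyldimethylsilyloxy)-2,6,6-trimethylcyclohex-1-ene-1-carboxylate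
Conditions: Pd(OAc)2 (cat.), PPh3, CO (1 atm), MeOH, Et3N, DMF, 70 °C
Reagents that add atoms: carbon monoxide, [C-]#[O+]; methanol, CO
Why: Pd-catalysed alkoxycarbonylation of a vinyl triflate (oxidative addition, CO insertion, methanolysis) installs the future C7 on the hindered tetrasubstituted alkene.

Step 4
Reactants: 9 methyl (4R)-4-(tert-butyldimethylsilyloxy)-2,6,6-trimethylcyclohex-1-ene-1-carboxylate
Product: 10 [(4R)-4-(tert-butyldimethylsilyloxy)-2,6,6-trimethylcyclohex-1-en-1-yl]methanol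
Conditions: DIBAL-H, CH2Cl2, −78 to 0 °C; Rochelle salt work-up
Reagents that add atoms: none
Why: DIBAL-H reduces the unsaturated ester 1,2 to the allylic alcohol that is needed to direct the epoxidation; the silyl ether is inert.

Step 5
Reactants: 10 [(4R)-4-(tert-butyldimethylsilyloxy)-2,6,6-trimethylcyclohex-1-en-1-yl]methanol; 11 tert-butyl hydroperoxide
Product: 12 [(1R,4S,6R)-4-(tert-butyldimethylsilyloxy)-2,2,6-trimethyl-7-oxabicyclo[4.1.0]heptan-1-yl]methanol (oxirane anti to the silyloxy group)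
Conditions: Ti(OiPr)4 (cat.), D-(−)-diethyl tartrate (cat.), t-BuOOH, 4 Å MS, CH2Cl2, −20 °C
Reagents that add atoms: tert-butyl hydroperoxide, CC(C)(C)OO
Why: Sharpless asymmetric epoxidation: the Ti–tartrate complex bound to the allylic hydroxyl delivers oxygen under reagent control, with D-(−)-DET to the ring face anti to the C4 silyloxy group, which sets both oxirane carbons (later C5/C6 and C5'/C6') at once.

Step 6
Reactants: 12 [(1R,4S,6R)-4-(tert-butyldimethylsilyloxy)-2,2,6-trimethyl-7-oxabicyclo[4.1.0]heptan-1-yl]methanol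
Product: 13 (1S,4S,6R)-4-(tert-butyldimethylsilyloxy)-2,2,6-trimethyl-7-oxabicyclo[4.1.0]heptane-1-carbaldehyde
Conditions: TPAP (cat.), NMO, 4 Å MS, CH2Cl2, rt
Reagents that add atoms: none
Why: Ley–Griffith oxidation is non-acidic and stops at the aldehyde; the α-carbon is quaternary, so nothing can epimerise.

Step 7
Reactants: 13 (1S,4S,6R)-4-(tert-butyldimethylsilyloxy)-2,2,6-trimethyl-7-oxabicyclo[4.1.0]heptane-1-carbaldehyde; 14 ethyl (2E)-4-(diethoxyphosphoryl)-3-methylbut-2-enoate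
Product: 16 ethyl (2E,4E)-5-[(1S,4S,6R)-4-(tert-butyldimethylsilyloxy)-2,2,6-trimethyl-7-oxabicyclo[4.1.0]heptan-1-yl]-3-methylpenta-2,4-dienoate, via lithiated phosphonate 15 (not isolated)
Conditions: LiHMDS, THF, −78 °C; then 13, −78 to 0 °C
Reagents that add atoms: ethyl (2E)-4-(diethoxyphosphoryl)-3-methylbut-2-enoate, CCOC(=O)/C=C(\C)CP(=O)(OCC)OCC
Why: Vinylogous Horner–Wadsworth–Emmons olefination of the non-enolisable aldehyde forms C7=C8 with E geometry and brings in the 9E trisubstituted alkene; any 9Z isomer would be removed by chromatography.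

Step 8
Reactants: 16 ethyl (2E,4E)-5-[(1S,4S,6R)-4-(tert-butyldimethylsilyloxy)-2,2,6-trimethyl-7-oxabicyclo[4.1.0]heptan-1-yl]-3-methylpenta-2,4-dienoate
Product: 17 (2E,4E)-5-[(1S,4S,6R)-4-(tert-butyldimethylsilyloxy)-2,2,6-trimethyl-7-oxabicyclo[4.1.0]heptan-1-yl]-3-methylpenta-2,4-dien-1-ol
Conditions: DIBAL-H, CH2Cl2, −78 °C; Rochelle salt work-up
Reagents that add atoms: none
Why: DIBAL-H at low temperature reduces the dienoate to the allylic alcohol faster than it attacks the hindered tetrasubstituted oxirane.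

Step 9
Reactants: 17 (2E,4E)-5-[(1S,4S,6R)-4-(tert-butyldimethylsilyloxy)-2,2,6-trimethyl-7-oxabicyclo[4.1.0]heptan-1-yl]-3-methylpenta-2,4-dien-1-ol; 18 carbon tetrabromide; 19 triphenylphosphine
Product: 21 {(2E,4E)-5-[(1S,4S,6R)-4-(tert-butyldimethylsilyloxy)-2,2,6-trimethyl-7-oxabicyclo[4.1.0]heptan-1-yl]-3-methylpenta-2,4-dien-1-yl}triphenylphosphonium bromide, via allylic bromide 20 (not isolated)
Conditions: CBr4 (1 equiv), PPh3 (1 equiv), 2,6-lutidine (cat.), CH2Cl2, −20 °C; then PPh3 (1.2 equiv), rt; precipitation with Et2O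
Reagents that add atoms: carbon tetrabromide, BrC(Br)(Br)Br; triphenylphosphine, c1ccccc1P(c1ccccc1)c1ccccc1
Why: Appel bromination under buffered, non-protic conditions followed by SN2 quaternisation of the primary allylic bromide gives the C15 Wittig salt without exposing the vinyl oxirane to acid.

Step 10
Reactants: 16 ethyl (2E,4E)-5-[(1S,4S,6R)-4-(tert-butyldimethylsilyloxy)-2,2,6-trimethyl-7-oxabicyclo[4.1.0]heptan-1-yl]-3-methylpenta-2,4-dienoate; 22 water
Product: 23 ethyl (2E,4E)-5-[(1R,2R,4S)-4-(tert-butyldimethylsilyloxy)-1,2-dihydroxy-2,6,6-trimethylcyclohexyl]-3-methylpenta-2,4-dienoate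
Conditions: 0.05 M H2SO4, THF/H2O (3:1), 0 °C; NaHCO3 quench
Reagents that add atoms: water, O
Why: Acid-catalysed epoxide hydrolysis: water attacks the protonated oxirane at the allylic C6 anti to the leaving oxygen (borderline SN2, trans-diaxial opening), so C6 is inverted and C5 retained to give the trans-5R,6R diol, while the conjugated ester disfavours charge at C8 and the silyl ether keeps O3 from competing.

Step 11
Reactants: 23 ethyl (2E,4E)-5-[(1R,2R,4S)-4-(tert-butyldimethylsilyloxy)-1,2-dihydroxy-2,6,6-trimethylcyclohexyl]-3-methylpenta-2,4-dienoate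
Product: 24 (1R,2R,4S)-4-(tert-butyldimethylsilyloxy)-1-[(1E,3E)-5-hydroxy-3-methylpenta-1,3-dien-1-yl]-2,6,6-trimethylcyclohexane-1,2-diol
Conditions: DIBAL-H (5 equiv), CH2Cl2/THF, −78 to −20 °C; Rochelle salt work-up
Reagents that add atoms: none
Why: Excess DIBAL-H covers the two free hydroxyls and reduces the ester to the primary allylic alcohol; no stereocentre is involved.

Step 12
Reactants: 24 (1R,2R,4S)-4-(tert-butyldimethylsilyloxy)-1-[(1E,3E)-5-hydroxy-3-methylpenta-1,3-dien-1-yl]-2,6,6-trimethylcyclohexane-1,2-diol; 18 carbon tetrabromide; 19 triphenylphosphine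
Product: 26 {(2E,4E)-5-[(1R,2R,4S)-4-(tert-butyldimethylsilyloxy)-1,2-dihydroxy-2,6,6-trimethylcyclohexyl]-3-methylpenta-2,4-dien-1-yl}triphenylphosphonium bromide, via allylic bromide 25 (not isolated)
Conditions: CBr4 (1 equiv), PPh3 (1 equiv), 2,6-lutidine (cat.), CH2Cl2, −20 °C; then PPh3 (1.2 equiv), rt; precipitation with Et2O
Reagents that add atoms: carbon tetrabromide, BrC(Br)(Br)Br; triphenylphosphine, c1ccccc1P(c1ccccc1)c1ccccc1
Why: Appel bromination should select the unhindered primary allylic hydroxyl over the two hindered tertiary ones, and PPh3 then displaces bromide (SN2) to give the second Wittig salt.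

Step 13
Reactants: 26 {(2E,4E)-5-[(1R,2R,4S)-4-(tert-butyldimethylsilyloxy)-1,2-dihydroxy-2,6,6-trimethylcyclohexyl]-3-methylpenta-2,4-dien-1-yl}triphenylphosphonium bromide; 27 (2E,4E,6E)-2,7-dimethylocta-2,4,6-trienedial
Product: 29 (all-E)-(3S,5R,6R)-3-(tert-butyldimethylsilyloxy)-5,6-dihydroxy-5,6-dihydro-12'-apo-β-caroten-12'-al, via phosphonium ylide 28 (not isolated)
Conditions: NaOMe, MeOH/CH2Cl2, 0 °C to rt, 27 (3 equiv); then EtOAc, reflux (11Z to 11E)
Reagents that add atoms: (2E,4E,6E)-2,7-dimethylocta-2,4,6-trienedial, O=C/C(C)=C/C=C/C=C(\C)C=O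
Why: Wittig olefination of the allylic ylide with an excess of the symmetrical dialdehyde should stop at mono-condensation (the product aldehyde is the more conjugated, less electrophilic one), the hindered 11Z isomer is equilibrated thermally to E, and methoxide tolerates the free tertiary hydroxyls.

Step 14
Reactants: 29 (all-E)-(3S,5R,6R)-3-(tert-butyldimethylsilyloxy)-5,6-dihydroxy-5,6-dihydro-12'-apo-β-caroten-12'-al; 21 {(2E,4E)-5-[(1S,4S,6R)-4-(tert-butyldimethylsilyloxy)-2,2,6-trimethyl-7-oxabicyclo[4.1.0]heptan-1-yl]-3-methylpenta-2,4-dien-1-yl}triphenylphosphonium bromide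
Product: 31 (all-E)-(3S,5R,6R,3'S,5'R,6'S)-3,3'-bis(tert-butyldimethylsilyloxy)-5',6'-epoxy-5,6,5',6'-tetrahydro-β,β-carotene-5,6-diol, via epoxy ylide 30 (not isolated)
Conditions: NaOMe, MeOH/CH2Cl2, 0 °C to rt; then EtOAc, brief reflux under Ar in the dark (11'Z to 11'E)
Reagents that add atoms: none
Why: The second Wittig olefination joins the epoxy C15 ylide to the C25 aldehyde and completes the C40 chain; the oxirane is stable to base, and the 11'Z isomer is isomerised thermally under neutral conditions.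

Step 15
Reactants: 31 (all-E)-(3S,5R,6R,3'S,5'R,6'S)-3,3'-bis(tert-butyldimethylsilyloxy)-5',6'-epoxy-5,6,5',6'-tetrahydro-β,β-carotene-5,6-diol
Product: 32 (all-E)-(3S,5R,6R,3'S,5'R,6'S)-5',6'-epoxy-5,6,5',6'-tetrahydro-β,β-carotene-3,5,6,3'-tetrol
Conditions: TBAF, THF, 0 °C to rt
Reagents that add atoms: none
Why: Fluoride-mediated desilylation is basic, so both secondary hydroxyls are freed without touching the acid-labile vinyl oxirane or the polyene.

Step 16
Reactants: 32 (all-E)-(3S,5R,6R,3'S,5'R,6'S)-5',6'-epoxy-5,6,5',6'-tetrahydro-β,β-carotene-3,5,6,3'-tetrol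
Product: 33 (all-E)-(3S,5R,6R,3'S,5'R,8'R)-5',8'-epoxy-5,6,5',8'-tetrahydro-β,β-carotene-3,5,6,3'-tetrol (CNP0210286.2)
Conditions: (±)-camphor-10-sulfonic acid (5 mol%), THF, −30 to 0 °C, Ar, dark; Et3N quench; chromatography on Et3N-deactivated silica, HPLC if an 8'S epimer is present
Reagents that add atoms: none
Why: Protonation of the oxirane oxygen and heterolysis of the allylic C6'–O bond should give a polyene-delocalised cation (C6'/C8'/C10'…) in which O5' stays bonded to C5'; O5' then bonds to C8', so the three-membered ring (O, C5', C6') grows by C7' and C8' into the 2,5-dihydrofuran and the alkene moves from C7'=C8' to C6'=C7'. This is the acid-catalysed 5,6-epoxide to 5,8-furanoid oxide rearrangement of carotenoid epoxides, a cationic vinyl-oxirane to 2,5-dihydrofuran ring expansion (formal suprafacial 1,3-shift of oxygen) that is also the presumed natural origin of such end groups. The ring closes by attack of the tethered O5' on the C8' terminus of the C6'–C7'–C8' allyl cation, formally a 5-endo-trig O–C closure that is feasible because the acceptor is a cation, while larger rings through C10' or C12' would need a Z alkene and cannot form. C5' is not touched and keeps its configuration, C6' loses its stereocentre, and the new C8' centre is controlled by C5': directly after ionisation O5' sits axial on the face it left, above the s-cis (7'E) allyl unit, and collapse on that same face places C9' trans to the C5' methyl, which is 8'R. The step needs (i) ionisation of the oxirane in preference to the tertiary allylic 6-OH of the other half, secured by ring strain and by the deactivating neighbouring 5-OH, (ii) capture by O5' ahead of the 3'-OH on the opposite face (which would give a 3',6'-oxide) or external nucleophiles, secured by the five-membered transition state and anhydrous conditions, and (iii) kinetic control at C8', secured by low temperature, a catalytic weak acid and an early basic quench, since re-ionisation of the product C8'–O bond would scramble this centre.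

Compound list
1 | (4R,6R)-4-hydroxy-2,2,6-trimethylcyclohexan-1-one ((−)-actinol) | O=C1C(C)(C)C[C@H](O)C[C@H]1C | starting material
2 | tert-butyldimethylsilyl chloride | CC(C)(C)[Si](C)(C)Cl | starting material
3 | (4R,6R)-4-(tert-butyldimethylsilyloxy)-2,2,6-trimethylcyclohexan-1-one | O=C1C(C)(C)C[C@H](O[Si](C)(C)C(C)(C)C)C[C@H]1C | intermediate
4 | N-phenylbis(trifluoromethanesulfonimide) | O=S(=O)(N(c1ccccc1)S(=O)(=O)C(F)(F)F)C(F)(F)F | starting material
5 | lithium (4R)-4-(tert-butyldimethylsilyloxy)-2,6,6-trimethylcyclohex-1-en-1-olate | CC1=C([O-])C(C)(C)C[C@H](O[Si](C)(C)C(C)(C)C)C1.[Li+] | intermediate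
6 | (4R)-4-(tert-butyldimethylsilyloxy)-2,6,6-trimethylcyclohex-1-en-1-yl trifluoromethanesulfonate | CC1=C(OS(=O)(=O)C(F)(F)F)C(C)(C)C[C@H](O[Si](C)(C)C(C)(C)C)C1 | intermediate
7 | carbon monoxide | [C-]#[O+] | starting material
8 | methanol | CO | starting material
9 | methyl (4R)-4-(tert-butyldimethylsilyloxy)-2,6,6-trimethylcyclohex-1-ene-1-carboxylate | CC1=C(C(=O)OC)C(C)(C)C[C@H](O[Si](C)(C)C(C)(C)C)C1 | intermediate
10 | [(4R)-4-(tert-butyldimethylsilyloxy)-2,6,6-trimethylcyclohex-1-en-1-yl]methanol | CC1=C(CO)C(C)(C)C[C@H](O[Si](C)(C)C(C)(C)C)C1 | intermediate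
11 | tert-butyl hydroperoxide | CC(C)(C)OO | starting material
12 | [(1R,4S,6R)-4-(tert-butyldimethylsilyloxy)-2,2,6-trimethyl-7-oxabicyclo[4.1.0]heptan-1-yl]methanol | OC[C@]12C(C)(C)C[C@H](O[Si](C)(C)C(C)(C)C)C[C@@]1(C)O2 | intermediate
13 | (1S,4S,6R)-4-(tert-butyldimethylsilyloxy)-2,2,6-trimethyl-7-oxabicyclo[4.1.0]heptane-1-carbaldehyde | O=C[C@]12C(C)(C)C[C@H](O[Si](C)(C)C(C)(C)C)C[C@@]1(C)O2 | intermediate
14 | ethyl (2E)-4-(diethoxyphosphoryl)-3-methylbut-2-enoate | CCOC(=O)/C=C(\C)CP(=O)(OCC)OCC | starting material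
15 | lithium salt of 14 deprotonated at C4 | [Li+].CCOC(=O)/C=C(\C)[CH-]P(=O)(OCC)OCC | intermediate
16 | ethyl (2E,4E)-5-[(1S,4S,6R)-4-(tert-butyldimethylsilyloxy)-2,2,6-trimethyl-7-oxabicyclo[4.1.0]heptan-1-yl]-3-methylpenta-2,4-dienoate | CCOC(=O)/C=C(C)/C=C/[C@]12C(C)(C)C[C@H](O[Si](C)(C)C(C)(C)C)C[C@@]1(C)O2 | intermediate
17 | (2E,4E)-5-[(1S,4S,6R)-4-(tert-butyldimethylsilyloxy)-2,2,6-trimethyl-7-oxabicyclo[4.1.0]heptan-1-yl]-3-methylpenta-2,4-dien-1-ol | OC/C=C(C)/C=C/[C@]12C(C)(C)C[C@H](O[Si](C)(C)C(C)(C)C)C[C@@]1(C)O2 | intermediate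
18 | carbon tetrabromide | BrC(Br)(Br)Br | starting material
19 | triphenylphosphine | c1ccccc1P(c1ccccc1)c1ccccc1 | starting material
20 | (1S,4S,6R)-1-[(1E,3E)-5-bromo-3-methylpenta-1,3-dien-1-yl]-4-(tert-butyldimethylsilyloxy)-2,2,6-trimethyl-7-oxabicyclo[4.1.0]heptane | BrC/C=C(C)/C=C/[C@]12C(C)(C)C[C@H](O[Si](C)(C)C(C)(C)C)C[C@@]1(C)O2 | intermediate
21 | {(2E,4E)-5-[(1S,4S,6R)-4-(tert-butyldimethylsilyloxy)-2,2,6-trimethyl-7-oxabicyclo[4.1.0]heptan-1-yl]-3-methylpenta-2,4-dien-1-yl}triphenylphosphonium bromide | [Br-].c1ccccc1[P+](c1ccccc1)(c1ccccc1)C/C=C(C)/C=C/[C@]12C(C)(C)C[C@H](O[Si](C)(C)C(C)(C)C)C[C@@]1(C)O2 | intermediate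
22 | water | O | starting material
23 | ethyl (2E,4E)-5-[(1R,2R,4S)-4-(tert-butyldimethylsilyloxy)-1,2-dihydroxy-2,6,6-trimethylcyclohexyl]-3-methylpenta-2,4-dienoate | CCOC(=O)/C=C(C)/C=C/[C@@]1(O)C(C)(C)C[C@H](O[Si](C)(C)C(C)(C)C)C[C@@]1(C)O | intermediate
24 | (1R,2R,4S)-4-(tert-butyldimethylsilyloxy)-1-[(1E,3E)-5-hydroxy-3-methylpenta-1,3-dien-1-yl]-2,6,6-trimethylcyclohexane-1,2-diol | OC/C=C(C)/C=C/[C@@]1(O)C(C)(C)C[C@H](O[Si](C)(C)C(C)(C)C)C[C@@]1(C)O | intermediate
25 | (1R,2R,4S)-1-[(1E,3E)-5-bromo-3-methylpenta-1,3-dien-1-yl]-4-(tert-butyldimethylsilyloxy)-2,6,6-trimethylcyclohexane-1,2-diol | BrC/C=C(C)/C=C/[C@@]1(O)C(C)(C)C[C@H](O[Si](C)(C)C(C)(C)C)C[C@@]1(C)O | intermediate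
26 | {(2E,4E)-5-[(1R,2R,4S)-4-(tert-butyldimethylsilyloxy)-1,2-dihydroxy-2,6,6-trimethylcyclohexyl]-3-methylpenta-2,4-dien-1-yl}triphenylphosphonium bromide | [Br-].c1ccccc1[P+](c1ccccc1)(c1ccccc1)C/C=C(C)/C=C/[C@@]1(O)C(C)(C)C[C@H](O[Si](C)(C)C(C)(C)C)C[C@@]1(C)O | intermediate
27 | (2E,4E,6E)-2,7-dimethylocta-2,4,6-trienedial | O=C/C(C)=C/C=C/C=C(\C)C=O | starting material
28 | ylide of 26 (triphenylphosphoranylidene at C11) | c1ccccc1P(c1ccccc1)(c1ccccc1)=C/C=C(C)/C=C/[C@@]1(O)C(C)(C)C[C@H](O[Si](C)(C)C(C)(C)C)C[C@@]1(C)O | intermediate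
29 | (all-E)-(3S,5R,6R)-3-(tert-butyldimethylsilyloxy)-5,6-dihydroxy-5,6-dihydro-12'-apo-β-caroten-12'-al | CC(/C=C/C=C(C)/C=C/[C@@]1(O)C(C)(C)C[C@H](O[Si](C)(C)C(C)(C)C)C[C@@]1(C)O)=C\C=C\C=C(C)\C=O | intermediate
30 | ylide of 21 (triphenylphosphoranylidene at C11') | c1ccccc1P(c1ccccc1)(c1ccccc1)=C/C=C(C)/C=C/[C@]12C(C)(C)C[C@H](O[Si](C)(C)C(C)(C)C)C[C@@]1(C)O2 | intermediate
31 | (all-E)-(3S,5R,6R,3'S,5'R,6'S)-3,3'-bis(tert-butyldimethylsilyloxy)-5',6'-epoxy-5,6,5',6'-tetrahydro-β,β-carotene-5,6-diol | CC(/C=C/C=C(C)/C=C/[C@@]1(O)C(C)(C)C[C@H](O[Si](C)(C)C(C)(C)C)C[C@@]1(C)O)=C\C=C\C=C(C)\C=C\C=C(/C)\C=C\[C@]12C(C)(C)C[C@H](O[Si](C)(C)C(C)(C)C)C[C@@]1(C)O2 | intermediate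
32 | (all-E)-(3S,5R,6R,3'S,5'R,6'S)-5',6'-epoxy-5,6,5',6'-tetrahydro-β,β-carotene-3,5,6,3'-tetrol | CC(/C=C/C=C(C)/C=C/[C@@]1(O)C(C)(C)C[C@H](O)C[C@@]1(C)O)=C\C=C\C=C(C)\C=C\C=C(/C)\C=C\[C@]12C(C)(C)C[C@H](O)C[C@@]1(C)O2 | intermediate
33 | (all-E)-(3S,5R,6R,3'S,5'R,8'R)-5',8'-epoxy-5,6,5',8'-tetrahydro-β,β-carotene-3,5,6,3'-tetrol (CNP0210286.2) | CC(/C=C/C=C(C)/C=C/[C@@]1(O)C(C)(C)C[C@H](O)C[C@@]1(C)O)=C\C=C\C=C(C)\C=C\C=C(/C)[C@H]1C=C2C(C)(C)C[C@H](O)C[C@@]2(C)O1 | target

Total step count: 16. Longest linear sequence: 14 steps (steps 1–7, 10–13, 14–16).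

Steps most likely to fail

1. Step 16. The facial selectivity at C8' may erode through ring flip and C6'–C7' rotation in the cation or through re-ionisation of the product ether, and the cation may be diverted into dehydration at the triol half or Z/E scrambling. Fallback, setting out from 16 and returning at 33: the same ring expansion is run on the C15 ester (anhydrous HCl in CHCl3) to give ethyl (2E)-3-[(2R,6S,7aR)-6-(tert-butyldimethylsilyloxy)-4,4,7a-trimethyl-2,4,5,6,7,7a-hexahydro-1-benzofuran-2-yl]but-2-enoate F1. At this small-molecule stage the C8 diastereomers are separable by ordinary chromatography and the unwanted one can be re-equilibrated with acid. DIBAL-H then gives the allylic alcohol F2, CBr4/PPh3 the allylic bromide F3 (used in the flask) and more PPh3 the phosphonium bromide F4. Its ylide F5 (NaOMe, in the flask) is condensed with 29 to the bis-silyl ether of the target F6, and TBAF gives 33.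

2. Step 10. Water may add with retention through a free cation or at C5, the oxirane may ring-expand instead of hydrolysing, and loss of the silyl ether would let O3 attack C6. Fallback, setting out from 13 and returning at 23: Wittig olefination of 13 with 1-(triphenylphosphoranylidene)propan-2-one (toluene, 90 °C) gives the epoxy enone F7. Its C8 is electron-poor, so dilute HClO4 in THF/H2O should hydrolyse it cleanly at C6 with inversion to the diol enone F8. Horner–Wadsworth–Emmons reaction of F8 with the sodium salt of triethyl phosphonoacetate F9 (NaH, THF, 0 °C, excess, formed in the flask) then gives 23 after removal of any geometric isomer.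

3. Step 9. The acid-labile vinyl oxirane may be opened or rearranged by bromophosphonium species or traces of HBr, and the allylic bromide may transpose. Fallback, setting out from 17 and returning at 31: Mitsunobu reaction of 17 with 1-phenyl-1H-tetrazole-5-thiol (PPh3, DIAD, THF, 0 °C) gives the tetrazolyl sulfide F10. Buffered H2O2 with catalytic ammonium molybdate gives the sulfone F11, and its potassium carbanion F12 (KHMDS, THF, −78 °C, formed in the presence of 29) undergoes Julia–Kocienski olefination with 29 to give 31.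

Further compounds
F1 | step 16 | ethyl (2E)-3-[(2R,6S,7aR)-6-(tert-butyldimethylsilyloxy)-4,4,7a-trimethyl-2,4,5,6,7,7a-hexahydro-1-benzofuran-2-yl]but-2-enoate | CCOC(=O)\C=C(/C)[C@H]1C=C2C(C)(C)C[C@H](O[Si](C)(C)C(C)(C)C)C[C@@]2(C)O1
F2 | step 16 | (2E)-3-[(2R,6S,7aR)-6-(tert-butyldimethylsilyloxy)-4,4,7a-trimethyl-2,4,5,6,7,7a-hexahydro-1-benzofuran-2-yl]but-2-en-1-ol | OC\C=C(/C)[C@H]1C=C2C(C)(C)C[C@H](O[Si](C)(C)C(C)(C)C)C[C@@]2(C)O1
F3 | step 16 | (2R,6S,7aR)-2-[(2E)-4-bromobut-2-en-2-yl]-6-(tert-butyldimethylsilyloxy)-4,4,7a-trimethyl-2,4,5,6,7,7a-hexahydro-1-benzofuran | BrC\C=C(/C)[C@H]1C=C2C(C)(C)C[C@H](O[Si](C)(C)C(C)(C)C)C[C@@]2(C)O1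
F4 | step 16 | {(2E)-3-[(2R,6S,7aR)-6-(tert-butyldimethylsilyloxy)-4,4,7a-trimethyl-2,4,5,6,7,7a-hexahydro-1-benzofuran-2-yl]but-2-en-1-yl}triphenylphosphonium bromide | [Br-].c1ccccc1[P+](c1ccccc1)(c1ccccc1)C\C=C(/C)[C@H]1C=C2C(C)(C)C[C@H](O[Si](C)(C)C(C)(C)C)C[C@@]2(C)O1
F5 | step 16 | ylide of F4 | c1ccccc1P(c1ccccc1)(c1ccccc1)=C\C=C(/C)[C@H]1C=C2C(C)(C)C[C@H](O[Si](C)(C)C(C)(C)C)C[C@@]2(C)O1
F6 | step 16 | (all-E)-(3S,5R,6R,3'S,5'R,8'R)-3,3'-bis(tert-butyldimethylsilyloxy)-5',8'-epoxy-5,6,5',8'-tetrahydro-β,β-carotene-5,6-diol | CC(/C=C/C=C(C)/C=C/[C@@]1(O)C(C)(C)C[C@H](O[Si](C)(C)C(C)(C)C)C[C@@]1(C)O)=C\C=C\C=C(C)\C=C\C=C(/C)[C@H]1C=C2C(C)(C)C[C@H](O[Si](C)(C)C(C)(C)C)C[C@@]2(C)O1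
F7 | step 10 | (3E)-4-[(1S,4S,6R)-4-(tert-butyldimethylsilyloxy)-2,2,6-trimethyl-7-oxabicyclo[4.1.0]heptan-1-yl]but-3-en-2-one | CC(=O)/C=C/[C@]12C(C)(C)C[C@H](O[Si](C)(C)C(C)(C)C)C[C@@]1(C)O2
F8 | step 10 | (3E)-4-[(1R,2R,4S)-4-(tert-butyldimethylsilyloxy)-1,2-dihydroxy-2,6,6-trimethylcyclohexyl]but-3-en-2-one | CC(=O)/C=C/[C@@]1(O)C(C)(C)C[C@H](O[Si](C)(C)C(C)(C)C)C[C@@]1(C)O
F9 | step 10 | sodium salt of triethyl phosphonoacetate | [Na+].CCOC(=O)[CH-]P(=O)(OCC)OCC
F10 | step 9 | 5-({(2E,4E)-5-[(1S,4S,6R)-4-(tert-butyldimethylsilyloxy)-2,2,6-trimethyl-7-oxabicyclo[4.1.0]heptan-1-yl]-3-methylpenta-2,4-dien-1-yl}sulfanyl)-1-phenyl-1H-tetrazole | c1ccccc1-n1nnnc1SC/C=C(C)/C=C/[C@]12C(C)(C)C[C@H](O[Si](C)(C)C(C)(C)C)C[C@@]1(C)O2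
F11 | step 9 | 5-({(2E,4E)-5-[(1S,4S,6R)-4-(tert-butyldimethylsilyloxy)-2,2,6-trimethyl-7-oxabicyclo[4.1.0]heptan-1-yl]-3-methylpenta-2,4-dien-1-yl}sulfonyl)-1-phenyl-1H-tetrazole | c1ccccc1-n1nnnc1S(=O)(=O)C/C=C(C)/C=C/[C@]12C(C)(C)C[C@H](O[Si](C)(C)C(C)(C)C)C[C@@]1(C)O2
F12 | step 9 | potassium salt of the α-sulfonyl carbanion of F11 | [K+].c1ccccc1-n1nnnc1S(=O)(=O)[CH-]/C=C(C)/C=C/[C@]12C(C)(C)C[C@H](O[Si](C)(C)C(C)(C)C)C[C@@]1(C)O2
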